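**Remark on the chemistry:** the locants O1 and C2–C7 of the target are kept for every intermediate, and the donor is carried as an ethyl ester because the glyoxylic ester in common supply is ethyl glyoxylate; the alkoxy group is lost in step 5.

**Numbering used throughout:** 1 vanillin; 2 silylated ring A aldehyde; 3 2-bromo-3-(trimethylsilyl)propene; 4 ethyl glyoxylate; 5 Grignard reagent from 3; 6 hydroxy ester; 7 acetoxy ester (donor); 8 cycloadduct ester; 9 C6 alcohol; 10 C6 silyl ether; 11 alkylborane; 12 C7 alcohol; 13 C7 aldehyde; 14 4-bromo-2,6-dimethoxyphenol; 15 its silyl ether; 16 aryllithium from 15; 17 C7 carbinol; 18 ketone (C4 epimers); 19 all-trans ketone; 20 target.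

## Analysis of the target

Target 20 is a 2,3,4-trisubstituted tetrahydrofuran. With the ring numbered O1, C2, C3, C4, C5 it carries the guaiacyl ring A on C2, the hydroxymethyl carbon C6 on C3 and the ketone carbon C7 (bearing the syringyl ring B) on C4; C5 is a free methylene. The three contiguous stereocentres are 2S, 3R and 4S: ring A is trans to C6 and C6 is trans to the aroyl group, so the ring is all-trans and ring A and the aroyl group share one face. C4 is α to the aryl ketone and can be equilibrated, and all-trans is the arrangement thermodynamics should favour. C2 and C3 cannot be corrected once C6 is an alcohol, so these two must be set under control, C2 in the absolute sense. Sensitive features are the two free phenols, the benzylic ether carbon C2 (ionisation under acid), the β-alkoxy ketone (β-elimination of O1 from C5) and the γ-hydroxy ketone, which can close to a hemiketal when C6 and C7 are cis. The difficulty is to make a benzylic ether stereocentre in one absolute configuration and to tell apart two oxygenated one-carbon branches and two electron-rich aryl groups. The route rests on this reading: C2–O1 is the carbonyl group of a ring A aldehyde, and C3–C4–C5 with the branch C7 on C4 is a trimethylenemethane unit whose C3 terminus carries C6 at the ester level.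

## Retrosynthetic reasoning

**20 from 19.** The last cut is that of the three O–Si bonds of 19. Both phenols are carried as triisopropylsilyl ethers and the C6 hydroxyl as a tert-butyldimethylsilyl ether, so one buffered fluoride treatment releases 20. Hydrogenolysable groups are avoided because C2–O1 is itself a benzylic ether, and acid-labile groups because acid ionises C2.

**19 from 18.** C4 is disconnected as a C–H bond: 19 comes from the C4-epimeric mixture 18 by enolate equilibration. C4 is therefore never set kinetically, and any earlier step may deliver either epimer. C6–O stays silylated here so that the cis epimer cannot withdraw from the equilibrium as a cyclic hemiketal.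

**18 from 13 and 16.** The bond between C7 and ring B is cut. Ketone 18 comes from carbinol 17 by oxidation, and 17 from aldehyde 13 and aryllithium 16, which is made from bromide 15. A Heck arylation of the methylene carbon of 10 with 15 would be shorter. It is not used because the tertiary alkylpalladium intermediate has β-hydrogens on C3 and C5 as well as on C7, and elimination into the ring would erase C3 or give an enol ether. Adding ring B as a nucleophile to C7 at the aldehyde level has no such ambiguity.

**13 from 10.** The C7–O bond is cut. Aldehyde 13 comes from alcohol 12, and 12 from the exocyclic alkene of 10 by anti-Markovnikov hydroboration through borane 11. The methylene carbon of 10 is thus the latent C7, and the same step creates C4 as a stereocentre of either configuration.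

**10 from 8.** C6 is taken back to the ester level: 10 is the silyl ether of alcohol 9, and 9 is the reduction product of ester 8. Reduction directly after ring formation removes the acidity of C3 and with it the risk that the alkene of 8 moves into conjugation.

**8 from 2 and 7.** This is the key disconnection: C2–C3 and O1–C5 are cut together. It is the only cut that returns the ring to a simple aldehyde, 2, and lets a chiral catalyst create C2. The three-carbon partner is the ester-substituted trimethylenemethane–palladium complex generated from 7. The forward reaction has to bond through the ester-bearing carbon, choose one face of 2, close the ring trans and leave the exocyclic alkene where it is.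

**7 from 3 and 4.** Donor 7 is the acetate of hydroxy ester 6, and 6 is cut between the vinyl carbon and the carbinol carbon into Grignard reagent 5 (from 3) and aldehyde 4. The ester sits on the acetate-bearing carbon and silicon on the methylene. The opposite placement (silicon on the ester α-carbon, acetate on the methylene) would lead to the same palladium complex, but it calls for an α-silyl β,γ-unsaturated ester. Carboalkoxylation of a metalated allylsilane favours the terminus remote from silicon and cannot be run in the presence of an acetate, so that placement has no short dependable access. Substituted trimethylenemethane–palladium complexes equilibrate to the isomer with the charge on the substituted carbon before they are trapped, so 7 serves equally.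

**2 from 1 and 15 from 14.** Both are phenol silylations of commercial materials.

## Alternatives that were turned down

**Alternative 1: Prins–pinacol ring contraction.**
- Disconnection: O1–C2 and C2–C3 are cut and C5 is moved back from C4 to C7. This gives aldehyde 2 and the tertiary allylic 1,2-diol A2, in which C7 is a carbinol carrying ring B and C5–OH is the primary hydroxyl.
- Forward key step: 2 and A2 form a dioxolane, and SnCl4 opens it to an oxocarbenium ion. The C3=C4 alkene attacks C2, and C5 shifts from C7 to C4 as C7 becomes the ketone, giving A1.
- For it: one step would build the ring, all three stereocentres in the all-trans sense and the ketone, with ring B already in place. In step economy after ring formation it is clearly stronger than the chosen route, which needs several steps to put ring B and the ketone oxygen on C7.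
- Against it: the carbinol of A2 is tertiary, allylic and benzylic to a very electron-rich ring, and would ionise under SnCl4 before it can direct anything. The alkene is 1,2-disubstituted and deactivated by the allylic acetoxy group, yet must develop charge at a secondary carbon. The absolute configuration would be relayed from the C7 carbinol through a chair in which aryl and complexed oxygen compete for the equatorial site, so its level cannot be predicted.
- Comparison: the chosen route takes C2 from a catalyst and not from a centre that is destroyed, and it avoids a fragile tertiary benzylic alcohol; it pays with more steps after the ring is made.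

**Alternative 2: carbene C–H insertion to a furofuranone.**
- Disconnection: only C2–C3 is cut. The ether O1–C5 and the C3–C4 bond are already present in the trans-disubstituted α-diazo lactone A4, whose lactone carbonyl is C6 and whose lactone oxygen sits on C7.
- Forward key step: Rh2(OAc)4 turns A4 into a carbene at C3, which inserts into the benzylic ether C–H bond at C2 and gives the cis-fused bicyclic lactone A3 with ring A on the convex face.
- For it: insertion into a C–H bond next to ether oxygen to form a five-membered ring is well precedented, and the bicyclic framework fixes C2 and C3. On precedent for the key step it is stronger than the chosen route.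
- Against it: the ring fusion forces the C3 and C4 branches cis, so C4 must still be inverted after the lactone is opened, and at that stage the cis γ-hydroxy ketone can close to a hemiketal. The absolute configuration has to be built into A4 through C7, a centre that is later oxidised away. The carbene may instead form an oxonium ylide at the ether oxygen or add to the electron-rich ring A. Unfolding needs lactone reduction, selective benzylic oxidation and equilibration, and A4 itself needs an asymmetric lactone synthesis and a diazo transfer.
- Comparison: the sequence is markedly longer. The chosen route offers a catalytic, enantioselective ring formation from a simple aldehyde and reaches the same late C4 equilibration with C6 protected.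

**Alternative 3: titanocene epoxide radical cyclisation.**
- Disconnection: C3–C4 is cut, leading to the epoxy propargyl ether A6, which already carries O1–C5 and ring B on the alkyne.
- Forward key step: Cp2TiCl opens the epoxide of A6 to a radical at C3 with C6–O bound to titanium. The radical adds to the alkyne and gives A5, with the hydroxymethyl group free and an exocyclic arylmethylene at C4.
- For it: the reaction class is established for tetrahydrofurans of this kind, and ring B and C7 are in place at once. Hydroboration–oxidation of the arylmethylene and oxidation would reach the ketone in fewer steps after ring formation than the chosen route needs. On both points it is stronger.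
- Against it: the ring-forming step does nothing for the absolute configuration of C2, which must be bought beforehand by resolution or asymmetric reduction. The trans relationship at C3 depends on the diastereoselectivity of a radical closure, titanium is stoichiometric, and A6 takes about five steps including an alkyne arylation.
- Comparison: the total step count is similar. The chosen route offers C2 and the ring in one catalytic step and the higher conceptual return; a simplified form of this alternative, with a terminal alkyne, is kept as the fallback for the key step.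

Key step: step 4

## Route

Step 1
Reactants: 1 vanillin
Product: 2 3-methoxy-4-[(triisopropylsilyl)oxy]benzaldehyde
Conditions: TIPSCl, imidazole, DMF, rt
Reagents that add atoms: triisopropylsilyl chloride, CC(C)[Si](Cl)(C(C)C)C(C)C
Why: Standard silylation of a phenol; the triisopropylsilyl ether is chosen because it has to survive acetate at 45 °C, hydride, alkaline peroxide, an aryllithium and DBU before it is removed by fluoride.

Step 2
Reactants: 3 2-bromo-3-(trimethylsilyl)propene; 4 ethyl glyoxylate
Product: 6 ethyl 2-hydroxy-3-[(trimethylsilyl)methyl]but-3-enoate (racemic), via alkenylmagnesium bromide 5 (not isolated)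
Conditions: Mg, THF, rt; then freshly distilled 4, THF, −78 °C; aq. NH4Cl
Reagents that add atoms: none
Why: Magnesium insertion into the vinyl bromide gives 5, which adds to the aldehyde carbonyl of 4 faster than to its ester at low temperature (Grignard addition). The product is racemic, which is immaterial because the carbinol carbon becomes part of a planar allyl unit in step 4.

Step 3
Reactants: 6 ethyl 2-hydroxy-3-[(trimethylsilyl)methyl]but-3-enoate
Product: 7 ethyl 2-acetoxy-3-[(trimethylsilyl)methyl]but-3-enoate (racemic)
Conditions: Ac2O, pyridine, DMAP (cat.), CH2Cl2, 0 °C → rt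
Reagents that add atoms: acetic anhydride, CC(=O)OC(C)=O
Why: DMAP-catalysed acetylation of the secondary alcohol installs the allylic leaving group, which in step 4 also serves as the desilylating agent.

Step 4
Reactants: 2 3-methoxy-4-[(triisopropylsilyl)oxy]benzaldehyde; 7 ethyl 2-acetoxy-3-[(trimethylsilyl)methyl]but-3-enoate
Product: 8 ethyl (2S,3S)-2-{3-methoxy-4-[(triisopropylsilyl)oxy]phenyl}-4-methylideneoxolane-3-carboxylate (2,3-trans)
Conditions: Pd2(dba)3·CHCl3 (2.5 mol%), chiral BINOL-derived phosphoramidite with a 2,5-diarylpyrrolidine amine part (10 mol%), In(acac)3 (10 mol%), 7 (1.5 equiv), toluene, 45 °C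
Reagents that add atoms: none
Why: Proposed new method: zerovalent palladium ionises the allylic acetate of 7 (both enantiomers converge), the acetate removes the trimethylsilyl group, and the zwitterionic trimethylenemethane–palladium complex settles by η3–η1 isomerisation into the form with the negative charge on the ester-bearing carbon; this carbon adds to the carbonyl carbon of 2 (C2–C3) and the resulting alkoxide attacks an unsubstituted terminus of the π-allyl unit (O1–C5), releasing the catalyst. The closest known reaction type is the palladium-catalysed enantioselective (3+2) cycloaddition of the unsubstituted trimethylenemethane donor with aryl aldehydes to 2-aryl-4-methylenetetrahydrofurans, together with acceptor-substituted donors adding to electron-poor alkenes through their substituted carbon. The tetrahydrofuran ring closes by intramolecular allylic substitution, formally 5-exo-tet with palladium leaving outside the ring, so the cycloaddition is stepwise. C2 is set by the chiral phosphoramidite on palladium, which must deliver the donor to the Si face of 2 to give 2S; if the first ligand antipode gives the 2R series, its mirror image is used. C3 is set relative to C2: trans is expected from the ring closure and is also the thermodynamic arrangement at this acidic position. The step needs bonding through the ester carbon and not through a methylene, which the charge localisation by the ester secures, and it must leave the exocyclic alkene out of conjugation, which the near-neutral medium, the moderate temperature and the immediate reduction in step 5 are meant to secure. In(acac)3 is added to activate the electron-rich aldehyde toward the stabilised and therefore weakly nucleophilic complex.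

Step 5
Reactants: 8 ethyl (2S,3S)-2-{3-methoxy-4-[(triisopropylsilyl)oxy]phenyl}-4-methylideneoxolane-3-carboxylate
Product: 9 [(2S,3R)-2-{3-methoxy-4-[(triisopropylsilyl)oxy]phenyl}-4-methylideneoxolan-3-yl]methanol
Conditions: i-Bu2AlH (2.5 equiv), CH2Cl2, −78 → 0 °C; aq. potassium sodium tartrate
Reagents that add atoms: none
Why: Hydride reduction of the ester to the primary alcohol leaves the aryl silyl ether and the alkene alone. It also ends the acidity of C3, so the trans relationship and the alkene position are secure from here on; the descriptor at C3 changes to R by priority only.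

Step 6
Reactants: 9 [(2S,3R)-2-{3-methoxy-4-[(triisopropylsilyl)oxy]phenyl}-4-methylideneoxolan-3-yl]methanol
Product: 10 tert-butyl{[(2S,3R)-2-{3-methoxy-4-[(triisopropylsilyl)oxy]phenyl}-4-methylideneoxolan-3-yl]methoxy}dimethylsilane
Conditions: TBSCl, imidazole, CH2Cl2, rt
Reagents that add atoms: tert-butyldimethylsilyl chloride, CC(C)(C)[Si](C)(C)Cl
Why: Silylation of the primary alcohol masks C6–OH, so that the hydroxyl created on C7 in step 7 is the only free one and C6 cannot form a hemiketal later.

Step 7
Reactants: 10 tert-butyl{[(2S,3R)-2-{3-methoxy-4-[(triisopropylsilyl)oxy]phenyl}-4-methylideneoxolan-3-yl]methoxy}dimethylsilane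
Product: 12 (2S,3R)-3-({[tert-butyl(dimethyl)silyl]oxy}methyl)-4-(hydroxymethyl)-2-{3-methoxy-4-[(triisopropylsilyl)oxy]phenyl}oxolane (C4 epimers), via B-alkyl-9-BBN adduct 11 (not isolated)
Conditions: 9-BBN (1.5 equiv), THF, 0 °C → rt; then aq. NaOH, 30% H2O2, 0 °C → rt
Reagents that add atoms: hydrogen peroxide, OO
Why: Anti-Markovnikov hydroboration–oxidation of the 1,1-disubstituted alkene puts boron and then oxygen on C7 and hydrogen on C4. Attack anti to the C3 arm should give mainly the 3,4-cis epimer, which does not matter because C4 is equilibrated in step 12.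

Step 8
Reactants: 12 (2S,3R)-3-({[tert-butyl(dimethyl)silyl]oxy}methyl)-4-(hydroxymethyl)-2-{3-methoxy-4-[(triisopropylsilyl)oxy]phenyl}oxolane (C4 epimers)
Product: 13 (2S,3R)-3-({[tert-butyl(dimethyl)silyl]oxy}methyl)-4-formyl-2-{3-methoxy-4-[(triisopropylsilyl)oxy]phenyl}oxolane (C4 epimers)
Conditions: Dess–Martin periodinane, NaHCO3, CH2Cl2, 0 °C → rt
Reagents that add atoms: none
Why: Dess–Martin oxidation of the primary alcohol under buffered, non-basic conditions gives the β-alkoxy aldehyde without β-elimination; it is used without delay.

Step 9
Reactants: 14 4-bromo-2,6-dimethoxyphenol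
Product: 15 (4-bromo-2,6-dimethoxyphenoxy)tri(propan-2-yl)silane
Conditions: TIPSCl, imidazole, DMF, 40 °C
Reagents that add atoms: triisopropylsilyl chloride, CC(C)[Si](Cl)(C(C)C)C(C)C
Why: Silylation of the flanked phenol; the triisopropylsilyl ether tolerates the lithiation and the later DBU treatment, during which it sits para to a ketone.

Step 10
Reactants: 15 (4-bromo-2,6-dimethoxyphenoxy)tri(propan-2-yl)silane; 13 (2S,3R)-3-({[tert-butyl(dimethyl)silyl]oxy}methyl)-4-formyl-2-{3-methoxy-4-[(triisopropylsilyl)oxy]phenyl}oxolane (C4 epimers)
Product: 17 (2S,3R)-3-({[tert-butyl(dimethyl)silyl]oxy}methyl)-4-{[3,5-dimethoxy-4-(triisopropylsilyloxy)phenyl](hydroxy)methyl}-2-{3-methoxy-4-[(triisopropylsilyl)oxy]phenyl}oxolane (epimers at C4 and C7), via aryllithium 16 (not isolated)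
Conditions: 15, n-BuLi, THF, −78 °C; then 13, −78 °C; aq. NH4Cl
Reagents that add atoms: none
Why: Bromine–lithium exchange gives 16, which adds to the aldehyde (1,2-addition of an aryllithium). The carbinol centre is removed in step 11 and C4 is corrected in step 12, so no selectivity is asked of this step.

Step 11
Reactants: 17 (2S,3R)-3-({[tert-butyl(dimethyl)silyl]oxy}methyl)-4-{[3,5-dimethoxy-4-(triisopropylsilyloxy)phenyl](hydroxy)methyl}-2-{3-methoxy-4-[(triisopropylsilyl)oxy]phenyl}oxolane
Product: 18 (2S,3R)-3-({[tert-butyl(dimethyl)silyl]oxy}methyl)-4-[3,5-dimethoxy-4-(triisopropylsilyloxy)benzoyl]-2-{3-methoxy-4-[(triisopropylsilyl)oxy]phenyl}oxolane (C4 epimers)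
Conditions: Dess–Martin periodinane, NaHCO3, CH2Cl2, rt
Reagents that add atoms: none
Why: Dess–Martin oxidation of the benzylic secondary alcohol gives the aryl ketone and merges the carbinol epimers.

Step 12
Reactants: 18 (2S,3R)-3-({[tert-butyl(dimethyl)silyl]oxy}methyl)-4-[3,5-dimethoxy-4-(triisopropylsilyloxy)benzoyl]-2-{3-methoxy-4-[(triisopropylsilyl)oxy]phenyl}oxolane (C4 epimers)
Product: 19 (2S,3R,4S)-3-({[tert-butyl(dimethyl)silyl]oxy}methyl)-4-[3,5-dimethoxy-4-(triisopropylsilyloxy)benzoyl]-2-{3-methoxy-4-[(triisopropylsilyl)oxy]phenyl}oxolane (all-trans)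
Conditions: DBU (0.3 equiv), anhydrous toluene, rt
Reagents that add atoms: none
Why: Thermodynamic equilibration through the C4 enolate should drive both epimers to the all-trans ketone, in which the aroyl group is trans to the C3 arm. C6–O is silylated so that the cis epimer cannot be held back as a hemiketal, and the C5–O1 bond lies near the nodal plane of the enolate, which disfavours β-elimination.

Step 13
Reactants: 19 (2S,3R,4S)-3-({[tert-butyl(dimethyl)silyl]oxy}methyl)-4-[3,5-dimethoxy-4-(triisopropylsilyloxy)benzoyl]-2-{3-methoxy-4-[(triisopropylsilyl)oxy]phenyl}oxolane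
Product: 20 (4-hydroxy-3,5-dimethoxyphenyl)[(3S,4R,5S)-5-(4-hydroxy-3-methoxyphenyl)-4-(hydroxymethyl)oxolan-3-yl]methanone (2S,3R,4S in the locants used here)
Conditions: TBAF (4 equiv), AcOH (4 equiv), THF, 0 °C → rt
Reagents that add atoms: none
Why: Fluoride cleaves the two aryl triisopropylsilyl ethers and the alkyl tert-butyldimethylsilyl ether in one global desilylation. Acetic acid buffers the phenoxides and the alkoxide so that C4 is not re-equilibrated and the ring is not opened; the trans γ-hydroxy ketone cannot close to a hemiketal.

## Compound list

1 | vanillin (4-hydroxy-3-methoxybenzaldehyde) | COc1cc(C=O)ccc1O | starting material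
2 | 3-methoxy-4-[(triisopropylsilyl)oxy]benzaldehyde | COc1cc(C=O)ccc1O[Si](C(C)C)(C(C)C)C(C)C | intermediate
3 | 2-bromo-3-(trimethylsilyl)propene | C=C(Br)C[Si](C)(C)C | starting material
4 | ethyl glyoxylate | CCOC(=O)C=O | starting material
5 | [3-(trimethylsilyl)prop-1-en-2-yl]magnesium bromide | C=C([Mg]Br)C[Si](C)(C)C | intermediate (not isolated)
6 | ethyl 2-hydroxy-3-[(trimethylsilyl)methyl]but-3-enoate (racemic) | CCOC(=O)C(O)C(=C)C[Si](C)(C)C | intermediate
7 | ethyl 2-acetoxy-3-[(trimethylsilyl)methyl]but-3-enoate (racemic) | CCOC(=O)C(OC(C)=O)C(=C)C[Si](C)(C)C | intermediate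
8 | ethyl (2S,3S)-2-{3-methoxy-4-[(triisopropylsilyl)oxy]phenyl}-4-methylideneoxolane-3-carboxylate | COc1cc([C@H]2OCC(=C)[C@@H]2C(=O)OCC)ccc1O[Si](C(C)C)(C(C)C)C(C)C | intermediate
9 | [(2S,3R)-2-{3-methoxy-4-[(triisopropylsilyl)oxy]phenyl}-4-methylideneoxolan-3-yl]methanol | COc1cc([C@H]2OCC(=C)[C@@H]2CO)ccc1O[Si](C(C)C)(C(C)C)C(C)C | intermediate
10 | tert-butyl{[(2S,3R)-2-{3-methoxy-4-[(triisopropylsilyl)oxy]phenyl}-4-methylideneoxolan-3-yl]methoxy}dimethylsilane | COc1cc([C@H]2OCC(=C)[C@@H]2CO[Si](C)(C)C(C)(C)C)ccc1O[Si](C(C)C)(C(C)C)C(C)C | intermediate
11 | B-alkyl-9-borabicyclo[3.3.1]nonane from 10, boron on C7 (C4 epimers) | COc1cc([C@H]2OCC(CB3C4CCCC3CCC4)[C@@H]2CO[Si](C)(C)C(C)(C)C)ccc1O[Si](C(C)C)(C(C)C)C(C)C | intermediate (not isolated)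
12 | (2S,3R)-3-({[tert-butyl(dimethyl)silyl]oxy}methyl)-4-(hydroxymethyl)-2-{3-methoxy-4-[(triisopropylsilyl)oxy]phenyl}oxolane (C4 epimers, 3,4-cis expected to predominate) | COc1cc([C@H]2OCC(CO)[C@@H]2CO[Si](C)(C)C(C)(C)C)ccc1O[Si](C(C)C)(C(C)C)C(C)C | intermediate
13 | (2S,3R)-3-({[tert-butyl(dimethyl)silyl]oxy}methyl)-4-formyl-2-{3-methoxy-4-[(triisopropylsilyl)oxy]phenyl}oxolane (C4 epimers) | COc1cc([C@H]2OCC(C=O)[C@@H]2CO[Si](C)(C)C(C)(C)C)ccc1O[Si](C(C)C)(C(C)C)C(C)C | intermediate
14 | 4-bromo-2,6-dimethoxyphenol | COc1cc(Br)cc(OC)c1O | starting material
15 | (4-bromo-2,6-dimethoxyphenoxy)tri(propan-2-yl)silane | COc1cc(Br)cc(OC)c1O[Si](C(C)C)(C(C)C)C(C)C | intermediate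
16 | [3,5-dimethoxy-4-(triisopropylsilyloxy)phenyl]lithium | [Li]c1cc(OC)c(O[Si](C(C)C)(C(C)C)C(C)C)c(OC)c1 | intermediate (not isolated)
17 | (2S,3R)-3-({[tert-butyl(dimethyl)silyl]oxy}methyl)-4-{[3,5-dimethoxy-4-(triisopropylsilyloxy)phenyl](hydroxy)methyl}-2-{3-methoxy-4-[(triisopropylsilyl)oxy]phenyl}oxolane (epimers at C4 and C7) | COc1cc([C@H]2OCC(C(O)c3cc(OC)c(O[Si](C(C)C)(C(C)C)C(C)C)c(OC)c3)[C@@H]2CO[Si](C)(C)C(C)(C)C)ccc1O[Si](C(C)C)(C(C)C)C(C)C | intermediate
18 | (2S,3R)-3-({[tert-butyl(dimethyl)silyl]oxy}methyl)-4-[3,5-dimethoxy-4-(triisopropylsilyloxy)benzoyl]-2-{3-methoxy-4-[(triisopropylsilyl)oxy]phenyl}oxolane (C4 epimers) | COc1cc([C@H]2OCC(C(=O)c3cc(OC)c(O[Si](C(C)C)(C(C)C)C(C)C)c(OC)c3)[C@@H]2CO[Si](C)(C)C(C)(C)C)ccc1O[Si](C(C)C)(C(C)C)C(C)C | intermediate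
19 | (2S,3R,4S)-3-({[tert-butyl(dimethyl)silyl]oxy}methyl)-4-[3,5-dimethoxy-4-(triisopropylsilyloxy)benzoyl]-2-{3-methoxy-4-[(triisopropylsilyl)oxy]phenyl}oxolane | COc1cc([C@H]2OC[C@@H](C(=O)c3cc(OC)c(O[Si](C(C)C)(C(C)C)C(C)C)c(OC)c3)[C@@H]2CO[Si](C)(C)C(C)(C)C)ccc1O[Si](C(C)C)(C(C)C)C(C)C | intermediate
20 | (4-hydroxy-3,5-dimethoxyphenyl)[(3S,4R,5S)-5-(4-hydroxy-3-methoxyphenyl)-4-(hydroxymethyl)oxolan-3-yl]methanone | COc1cc([C@H]2OC[C@@H](C(=O)c3cc(OC)c(O)c(OC)c3)[C@@H]2CO)ccc1O | target

## Step count and least certain steps

Total step count: 13. Longest linear sequence: 11 steps (from 3 through steps 2–8 and 10–13).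

**Step 4 (key step).**
- What may go wrong: the ester-stabilised complex may add too slowly to the electron-rich aldehyde, so that protonation of the complex and loss of the donor as a desilylated conjugated ester take over. Face selection at the aldehyde may be poor, because ligands of this family were developed for the unsubstituted, more reactive complex. The acetate present may also move the exocyclic alkene into conjugation or allow closure to the C3 epimer.
- Fallback (known chemistry, a radical ring closure in place of the cycloaddition), setting out from 2 and rejoining at 9: CH2=CHMgBr adds to 2 to give racemic 1-{3-methoxy-4-[(triisopropylsilyl)oxy]phenyl}prop-2-en-1-ol F1. Lipase-catalysed acetylation (immobilised Candida antarctica lipase B, vinyl acetate) should leave the (S)-alcohol F2 and turn its antipode into the (R)-acetate F3, which is separated. O-Propargylation of F2 (NaH, propargyl bromide, THF) gives the propargyl ether F4. Epoxidation of its vinyl group (mCPBA, NaHCO3) gives the epoxide F5 as a mixture at the new centre, which is of no consequence because that carbon becomes a radical. Cp2TiCl (from Cp2TiCl2 and Zn, THF) opens the epoxide to the secondary radical at C3, which closes 5-exo-dig onto the alkyne (C3–C4); reduction of the vinyl radical and acidic work-up should then give 9 with the 2,3-trans arrangement, and the route continues with step 6.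

**Step 2.**
- What may go wrong: the monomeric aldehyde 4 re-oligomerises or carries water, which destroys 5, and 5 may also attack the ester, so conversion to 6 is low.
- Fallback, setting out from 3 and rejoining at 6: 5 is made as before and acylated with diethyl oxalate at −78 °C to give the keto ester ethyl 2-oxo-3-[(trimethylsilyl)methyl]but-3-enoate F6. 1,2-Reduction with NaBH4 and CeCl3·7H2O in ethanol at low temperature should give 6.

**Step 10.**
- What may go wrong: deprotonation of the α-branched β-alkoxy aldehyde by 16 in place of addition, which returns 13 on work-up and consumes the aryllithium.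
- Fallback, setting out from 13 and rejoining at 18: chlorite oxidation (NaClO2, NaH2PO4, 2-methylbut-2-ene) gives the carboxylic acid F7. Coupling with N,O-dimethylhydroxylamine (carbodiimide, N-methylmorpholine) gives the Weinreb amide F8. Aryllithium 16 then adds once to F8 and gives ketone 18 directly, without a carbinol stage.

**Step 12.**
- What may go wrong: the enolate may expel O1 from C5 and open the ring, the base may strip the silyl group from the para-acyl phenol of ring B, or equilibration may stop short of the all-trans isomer.
- Fallback, setting out from 13 and rejoining at 19: the equilibration is moved one stage earlier and done without an enolate. Pyrrolidine and acetic acid (20 mol% each, CH2Cl2) epimerise 13 through its enamine to the 3,4-trans aldehyde F9. Addition of 16 at −78 °C gives the trans carbinol F10, and buffered Dess–Martin oxidation then gives 19 without a base treatment of the ketone.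

## Further compounds

F1 | step 4 | rac-1-{3-methoxy-4-[(triisopropylsilyl)oxy]phenyl}prop-2-en-1-ol | COc1cc(C(O)C=C)ccc1O[Si](C(C)C)(C(C)C)C(C)C
F2 | step 4 | (S)-1-{3-methoxy-4-[(triisopropylsilyl)oxy]phenyl}prop-2-en-1-ol | COc1cc([C@@H](O)C=C)ccc1O[Si](C(C)C)(C(C)C)C(C)C
F3 | step 4 | (R)-1-{3-methoxy-4-[(triisopropylsilyl)oxy]phenyl}prop-2-en-1-yl acetate | COc1cc([C@H](OC(C)=O)C=C)ccc1O[Si](C(C)C)(C(C)C)C(C)C
F4 | step 4 | triisopropyl{2-methoxy-4-[(1S)-1-(prop-2-yn-1-yloxy)prop-2-en-1-yl]phenoxy}silane | COc1cc([C@@H](OCC#C)C=C)ccc1O[Si](C(C)C)(C(C)C)C(C)C
F5 | step 4 | triisopropyl{2-methoxy-4-[oxiran-2-yl(prop-2-yn-1-yloxy)methyl]phenoxy}silane, benzylic carbon as in F4, both epoxide epimers | COc1cc([C@@H](OCC#C)C2CO2)ccc1O[Si](C(C)C)(C(C)C)C(C)C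
F6 | step 2 | ethyl 2-oxo-3-[(trimethylsilyl)methyl]but-3-enoate | CCOC(=O)C(=O)C(=C)C[Si](C)(C)C
F7 | step 10 | (2S,3R)-3-({[tert-butyl(dimethyl)silyl]oxy}methyl)-2-{3-methoxy-4-[(triisopropylsilyl)oxy]phenyl}oxolane-4-carboxylic acid (C4 epimers) | COc1cc([C@H]2OCC(C(=O)O)[C@@H]2CO[Si](C)(C)C(C)(C)C)ccc1O[Si](C(C)C)(C(C)C)C(C)C
F8 | step 10 | N-methoxy-N-methyl amide of F7 (C4 epimers) | COc1cc([C@H]2OCC(C(=O)N(C)OC)[C@@H]2CO[Si](C)(C)C(C)(C)C)ccc1O[Si](C(C)C)(C(C)C)C(C)C
F9 | step 12 | (2S,3R,4S)-3-({[tert-butyl(dimethyl)silyl]oxy}methyl)-4-formyl-2-{3-methoxy-4-[(triisopropylsilyl)oxy]phenyl}oxolane | COc1cc([C@H]2OC[C@@H](C=O)[C@@H]2CO[Si](C)(C)C(C)(C)C)ccc1O[Si](C(C)C)(C(C)C)C(C)C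
F10 | step 12 | (2S,3R,4S)-3-({[tert-butyl(dimethyl)silyl]oxy}methyl)-4-{[3,5-dimethoxy-4-(triisopropylsilyloxy)phenyl](hydroxy)methyl}-2-{3-methoxy-4-[(triisopropylsilyl)oxy]phenyl}oxolane (carbinol epimers) | COc1cc([C@H]2OC[C@@H](C(O)c3cc(OC)c(O[Si](C(C)C)(C(C)C)C(C)C)c(OC)c3)[C@@H]2CO[Si](C)(C)C(C)(C)C)ccc1O[Si](C(C)C)(C(C)C)C(C)C
A1 | alternative 1 | all-trans 2-aryl-3-(acetoxymethyl)-4-aroyltetrahydrofuran, both phenols as triisopropylsilyl ethers | COc1cc([C@H]2OC[C@@H](C(=O)c3cc(OC)c(O[Si](C(C)C)(C(C)C)C(C)C)c(OC)c3)[C@@H]2COC(C)=O)ccc1O[Si](C(C)C)(C(C)C)C(C)C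
A2 | alternative 1 | (E)-4,5-dihydroxy-4-[3,5-dimethoxy-4-(triisopropylsilyloxy)phenyl]pent-2-en-1-yl acetate, single enantiomer, carbinol configuration left open as discussed | CC(=O)OC/C=C/C(O)(CO)c1cc(OC)c(O[Si](C(C)C)(C(C)C)C(C)C)c(OC)c1
A3 | alternative 2 | cis-fused 2,6-diaryl-3,7-dioxabicyclo[3.3.0]octan-8-one, ring A on the convex face, both phenols as tert-butyldimethylsilyl ethers | COc1cc([C@H]2OC[C@H]3[C@@H]2C(=O)O[C@@H]3c2cc(OC)c(O[Si](C)(C)C(C)(C)C)c(OC)c2)ccc1O[Si](C)(C)C(C)(C)C
A4 | alternative 2 | trans-3-diazo-5-aryl-4-[(arylmethoxy)methyl]oxolan-2-one (ring B on the lactone, ring A on the benzyl ether) | COc1cc(COC[C@H]3C(=[N+]=[N-])C(=O)O[C@@H]3c2cc(OC)c(O[Si](C)(C)C(C)(C)C)c(OC)c2)ccc1O[Si](C)(C)C(C)(C)C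
A5 | alternative 3 | trans-2-aryl-3-(hydroxymethyl)-4-(arylmethylidene)tetrahydrofuran, both phenols as tert-butyldimethylsilyl ethers | COc1cc([C@H]2OC/C(=C\c3cc(OC)c(O[Si](C)(C)C(C)(C)C)c(OC)c3)[C@@H]2CO)ccc1O[Si](C)(C)C(C)(C)C
A6 | alternative 3 | 3-arylprop-2-ynyl ether of 1-aryl-2,3-epoxypropan-1-ol, benzylic carbon configured as C2 of 20, both epoxide epimers | COc1cc([C@@H](OCC#Cc2cc(OC)c(O[Si](C)(C)C(C)(C)C)c(OC)c2)C3CO3)ccc1O[Si](C)(C)C(C)(C)C
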